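## Retrosynthetic overview

1. Target ⇐ Boc removal ⇐ seco alkenyl iodide/tetramic acid, closed by a new Pd-catalysed carbonylative macrocyclisation that acylates C-3 of the tetramic acid (16-membered ring, formed last).
2. Seco compound ⇐ (Z)-enoic acid of the tricyclic core + Boc-L-ornithine (amide, then tetramic acid through Meldrum's acid); the acid ⇐ tricyclic aldehyde ester (Takai iodo-olefination, Still–Gennari olefination, acetyl unmasked).
3. Ring C ⇐ enal–enoate by organocatalytic reductive Michael cyclisation (sets C-6 and C-7).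
4. Rings A and B together ⇐ acyclic tetraenal by an iminium-catalysed, trans-selective intramolecular Diels–Alder reaction (sets C-3a, C-5a, C-8a, C-8b).
5. Tetraenal ⇐ (R)-benzyloxazolidinone crotonimide (Sakurai allylation sets C-2, Evans C-acylation sets C-3), cross-metathesis and HWE with a pentadienylphosphonate. Ring order: A+B, then C, then tetramic acid, then macrocycle.

Assumption: the target is taken as the 4-hydroxy (enol) tautomer drawn in the given SMILES; tautomers of the acyl tetramic acid are treated as one compound.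

Abbreviations and labels: TBS = tert-butyldimethylsilyl; Boc = tert-butoxycarbonyl. Core numbering is that of as-indacene: ring A = C-1, C-2 (CH3), C-3 (acetyl or its precursor), C-3a, C-8b; ring B = C-3a, C-4=C-5, C-5a, C-8a, C-8b; ring C = C-5a, C-6 (amide arm), C-7 (enone arm), C-8, C-8a. "tc" (target configuration) means: with ring B drawn flat, H-3a, H-5a, H-8a, H-7, the C-3 substituent, the C-2 methyl and the C-6 arm point up; H-8b, H-3, H-2, H-6 and the C-7 arm point down, in the absolute sense of the SMILES. DHI-6-yl = 1,2,3,3a,5a,6,7,8,8a,8b-decahydro-as-indacen-6-yl (tc). In the hexahydroindene intermediates, indene C-1, C-2, C-3a, C-4, C-5, C-7a are core C-3, C-2, C-8b, C-8a, C-5a, C-3a.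

## Route

Step 1
Reactants: 1 (4R)-4-benzyl-1,3-oxazolidin-2-one; 2 (2E)-but-2-enoyl chloride
Product: 3 (4R)-4-benzyl-3-[(2E)-but-2-enoyl]-1,3-oxazolidin-2-one
Conditions: nBuLi, THF, −78 °C; then 2, −78 to 0 °C
Reagents that add atoms: none
Why: N-acylation of the lithiated oxazolidinone by the acid chloride gives the enoyl imide; no stereocentre is formed.

Step 2
Reactants: 3 (4R)-4-benzyl-3-[(2E)-but-2-enoyl]-1,3-oxazolidin-2-one
Product: 4 (4R)-4-benzyl-3-[(3R)-3-methylhex-5-enoyl]-1,3-oxazolidin-2-one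
Conditions: TiCl4, allyltrimethylsilane, CH2Cl2, −78 °C
Reagents that add atoms: allyltrimethylsilane, C=CC[Si](C)(C)C
Why: Hosomi–Sakurai conjugate allylation of the TiCl4-chelated s-cis enoyl imide takes place on the β-carbon face opposite the benzyl group, which sets the future C-2 methyl centre as (3R).

Step 3
Reactants: 4 (4R)-4-benzyl-3-[(3R)-3-methylhex-5-enoyl]-1,3-oxazolidin-2-one
Product: 5 (4R)-3-[(2S,3R)-2-acetyl-3-methylhex-5-enoyl]-4-benzyl-1,3-oxazolidin-2-one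
Conditions: LiN(iPr)2, THF, −78 °C; then AcCl, −78 °C
Reagents that add atoms: acetyl chloride, CC(Cl)=O
Why: Evans C-acylation of the chelated (Z)-lithium imide enolate from the face opposite benzyl sets the future C-3 centre (2S), and the β-keto imide resists epimerisation because enolisation would incur A(1,3) strain.

Step 4
Reactants: 5 (4R)-3-[(2S,3R)-2-acetyl-3-methylhex-5-enoyl]-4-benzyl-1,3-oxazolidin-2-one
Product: 6 (4R)-4-benzyl-3-[(2S,3R)-2-[(1R)-1-hydroxyethyl]-3-methylhex-5-enoyl]-1,3-oxazolidin-2-one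
Conditions: Zn(BH4)2, CH2Cl2/Et2O, −20 °C
Reagents that add atoms: none
Why: chelation-controlled hydride reduction of the β-keto imide gives the syn (1R)-carbinol without touching the imide; this carbinol only masks the acetyl group and is re-oxidised in step 20.

Step 5
Reactants: 6 (4R)-4-benzyl-3-[(2S,3R)-2-[(1R)-1-hydroxyethyl]-3-methylhex-5-enoyl]-1,3-oxazolidin-2-one
Product: 7 (4R)-4-benzyl-3-[(2S,3R)-2-[(1R)-1-(TBSO)ethyl]-3-methylhex-5-enoyl]-1,3-oxazolidin-2-one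
Conditions: TBSOTf, 2,6-lutidine, CH2Cl2, 0 °C
Reagents that add atoms: tert-butyldimethylsilyl triflate, CC(C)(C)[Si](C)(C)OS(=O)(=O)C(F)(F)F
Why: silylation of the secondary alcohol with the silyl triflate protects the carbinol through the hydride steps that follow.

Step 6
Reactants: 7 (4R)-4-benzyl-3-[(2S,3R)-2-[(1R)-1-(TBSO)ethyl]-3-methylhex-5-enoyl]-1,3-oxazolidin-2-one
Product: 8 (2R,3R)-2-[(1R)-1-(TBSO)ethyl]-3-methylhex-5-en-1-ol
Conditions: LiBH4, MeOH (1 equiv), THF, 0 °C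
Reagents that add atoms: none
Why: reductive cleavage of the N-acyl oxazolidinone gives the primary alcohol and returns the auxiliary, with no stereocentre affected.

Step 7
Reactants: 8 (2R,3R)-2-[(1R)-1-(TBSO)ethyl]-3-methylhex-5-en-1-ol
Product: 9 (2R,3R,5E)-2-[(1R)-1-(TBSO)ethyl]-7,7-diethoxy-3-methylhept-5-en-1-ol
Conditions: acrolein diethyl acetal (5 equiv), second-generation Hoveyda–Grubbs catalyst RuCl2(H2IMes)(=CH-C6H4-2-OiPr) (5 mol%), CH2Cl2, 40 °C
Reagents that add atoms: acrolein diethyl acetal, C=CC(OCC)OCC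
Why: olefin cross-metathesis of the terminal alkene with the acrolein acetal gives the (E)-configured masked enal, and the free hydroxyl is tolerated.

Step 8
Reactants: 9 (2R,3R,5E)-2-[(1R)-1-(TBSO)ethyl]-7,7-diethoxy-3-methylhept-5-en-1-ol
Product: 10 (2S,3R,5E)-2-[(1R)-1-(TBSO)ethyl]-7,7-diethoxy-3-methylhept-5-enal
Conditions: Dess–Martin periodinane, NaHCO3, CH2Cl2, 0 °C
Reagents that add atoms: none
Why: buffered Dess–Martin oxidation gives the α-branched aldehyde without epimerisation or acetal loss.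

Step 9
Reactants: 11 penta-1,4-dien-3-ol
Product: 12 (3E)-5-bromopenta-1,3-diene
Conditions: 48% aq. HBr, 0 °C
Reagents that add atoms: hydrogen bromide, Br
Why: acid-mediated allylic substitution with transposition gives the conjugated primary (E)-bromide under thermodynamic control.

Step 10
Reactants: 12 (3E)-5-bromopenta-1,3-diene
Product: 13 diethyl [(2E)-penta-2,4-dien-1-yl]phosphonate
Conditions: P(OEt)3, neat, 120 °C
Reagents that add atoms: triethyl phosphite, CCOP(OCC)OCC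
Why: Michaelis–Arbuzov reaction of the allylic bromide gives the phosphonate with the (E)-diene retained.

Step 11
Reactants: 10 (2S,3R,5E)-2-[(1R)-1-(TBSO)ethyl]-7,7-diethoxy-3-methylhept-5-enal; 13 diethyl [(2E)-penta-2,4-dien-1-yl]phosphonate
Product: 14 (3E,5E,7R,8R,10E)-7-[(1R)-1-(TBSO)ethyl]-12,12-diethoxy-8-methyldodeca-1,3,5,10-tetraene
Conditions: 13, LiN(SiMe3)2, THF, −78 °C; then 10, −78 °C to rt
Reagents that add atoms: none
Why: Horner–Wadsworth–Emmons olefination with the allylic phosphonate anion forms the new alkene (E)-selectively to give the (E,E)-triene, and addition at low temperature keeps the α-stereocentre intact.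

Step 12
Reactants: 14 (3E,5E,7R,8R,10E)-7-[(1R)-1-(TBSO)ethyl]-12,12-diethoxy-8-methyldodeca-1,3,5,10-tetraene
Product: 16 1-[(1R)-1-(TBSO)ethyl]-5-ethenyl-2-methyl-2,3,3a,4,5,7a-hexahydro-1H-indene-4-carbaldehyde (tc), via tetraenal 15 (not isolated)
Conditions: (2S,5S)-5-benzyl-2-tert-butyl-3-methylimidazolidin-4-one·TFA (20 mol%), MeCN/H2O (95:5), 4 °C
Reagents that add atoms: water, O
Why: the wet ammonium salt hydrolyses the enal acetal and the iminium ion of 15 undergoes an intramolecular Diels–Alder reaction through the endo transition state that gives the trans-fused hydrindene; the benzyl group of the catalyst shields one dienophile face and A(1,3) strain keeps H-3 in the diene plane so the tether adds anti to the silyloxyethyl group (matched), which sets C-3a, C-8b, C-8a and C-5a.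

Step 13
Reactants: 16 1-[(1R)-1-(TBSO)ethyl]-5-ethenyl-2-methyl-2,3,3a,4,5,7a-hexahydro-1H-indene-4-carbaldehyde (tc)
Product: 17 methyl (2E)-3-[1-[(1R)-1-(TBSO)ethyl]-4-formyl-2-methyl-2,3,3a,4,5,7a-hexahydro-1H-inden-5-yl]prop-2-enoate (tc)
Conditions: methyl acrylate (10 equiv), second-generation Hoveyda–Grubbs catalyst (10 mol%), CH2Cl2, 40 °C
Reagents that add atoms: methyl acrylate, C=CC(=O)OC
Why: cross-metathesis of the vinyl group with methyl acrylate gives the (E)-enoate, while the ring alkene (internal, unstrained, hindered) and the aldehyde do not react.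

Step 14
Reactants: 17 methyl (2E)-3-[1-[(1R)-1-(TBSO)ethyl]-4-formyl-2-methyl-2,3,3a,4,5,7a-hexahydro-1H-inden-5-yl]prop-2-enoate (tc)
Product: 18 methyl (2E)-3-[1-[(1R)-1-(TBSO)ethyl]-2-methyl-4-[(1E)-3-oxoprop-1-en-1-yl]-2,3,3a,4,5,7a-hexahydro-1H-inden-5-yl]prop-2-enoate (tc)
Conditions: Ph3P=CHCHO, toluene, 80 °C
Reagents that add atoms: (triphenylphosphoranylidene)acetaldehyde, O=CC=P(c1ccccc1)(c1ccccc1)c1ccccc1
Why: Wittig reaction of the stabilised formyl ylide with the aldehyde (the enoate is inert) gives the (E)-enal by two-carbon homologation.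

Step 15
Reactants: 18 methyl (2E)-3-[1-[(1R)-1-(TBSO)ethyl]-2-methyl-4-[(1E)-3-oxoprop-1-en-1-yl]-2,3,3a,4,5,7a-hexahydro-1H-inden-5-yl]prop-2-enoate (tc)
Product: 19 methyl 2-[3-[(1R)-1-(TBSO)ethyl]-7-formyl-2-methyl-DHI-6-yl]acetate
Conditions: (2S,5S)-5-benzyl-2-tert-butyl-3-methylimidazolidin-4-one·HCl (20 mol%), Hantzsch ester (1.2 equiv), dioxane, rt
Reagents that add atoms: none
Why: organocatalytic reductive Michael cyclisation, in which only the enal forms an iminium ion, the Hantzsch ester delivers hydride to C-8 and the resulting enamine adds 5-exo to the enoate; A(1,3) strain at C-5a places the ester arm on the convex face (C-6) and the C-7 aldehyde equilibrates through the enamine to the trans isomer.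

Step 16
Reactants: 19 methyl 2-[3-[(1R)-1-(TBSO)ethyl]-7-formyl-2-methyl-DHI-6-yl]acetate
Product: 20 methyl 2-[3-[(1R)-1-(TBSO)ethyl]-7-[(E)-2-iodoethenyl]-2-methyl-DHI-6-yl]acetate
Conditions: CrCl2, CHI3, THF/dioxane, 0 °C to rt
Reagents that add atoms: iodoform, IC(I)I
Why: Takai olefination converts the aldehyde into the (E)-alkenyl iodide under non-basic conditions that leave C-7 and the ester untouched.

Step 17
Reactants: 20 methyl 2-[3-[(1R)-1-(TBSO)ethyl]-7-[(E)-2-iodoethenyl]-2-methyl-DHI-6-yl]acetate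
Product: 21 2-[3-[(1R)-1-(TBSO)ethyl]-7-[(E)-2-iodoethenyl]-2-methyl-DHI-6-yl]acetaldehyde
Conditions: iBu2AlH (1.1 equiv), CH2Cl2, −78 °C
Reagents that add atoms: none
Why: partial reduction of the unhindered methyl ester stops at the tetrahedral aluminium hemiacetal at −78 °C and gives the aldehyde on work-up.

Step 18
Reactants: 21 2-[3-[(1R)-1-(TBSO)ethyl]-7-[(E)-2-iodoethenyl]-2-methyl-DHI-6-yl]acetaldehyde
Product: 22 methyl (2Z)-4-[3-[(1R)-1-(TBSO)ethyl]-7-[(E)-2-iodoethenyl]-2-methyl-DHI-6-yl]but-2-enoate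
Conditions: (CF3CH2O)2P(O)CH2CO2Me, KN(SiMe3)2, 18-crown-6, THF, −78 °C
Reagents that add atoms: methyl bis(2,2,2-trifluoroethyl)phosphonoacetate, COC(=O)CP(=O)(OCC(F)(F)F)OCC(F)(F)F
Why: Still–Gennari olefination gives the (Z)-enoate by fast, irreversible elimination from the electron-poor phosphonate adduct.

Step 19
Reactants: 22 methyl (2Z)-4-[3-[(1R)-1-(TBSO)ethyl]-7-[(E)-2-iodoethenyl]-2-methyl-DHI-6-yl]but-2-enoate
Product: 23 methyl (2Z)-4-[3-[(1R)-1-hydroxyethyl]-7-[(E)-2-iodoethenyl]-2-methyl-DHI-6-yl]but-2-enoate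
Conditions: HF·pyridine, pyridine, THF, 0 °C to rt
Reagents that add atoms: none
Why: fluoride-mediated desilylation frees the secondary alcohol without affecting the alkenyl iodide or the (Z)-enoate.

Step 20
Reactants: 23 methyl (2Z)-4-[3-[(1R)-1-hydroxyethyl]-7-[(E)-2-iodoethenyl]-2-methyl-DHI-6-yl]but-2-enoate
Product: 24 methyl (2Z)-4-[3-acetyl-7-[(E)-2-iodoethenyl]-2-methyl-DHI-6-yl]but-2-enoate
Conditions: Dess–Martin periodinane, NaHCO3, CH2Cl2, rt
Reagents that add atoms: none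
Why: Dess–Martin oxidation unmasks the acetyl group under neutral conditions, so the C-3 centre set in step 3 is not epimerised.

Step 21
Reactants: 24 methyl (2Z)-4-[3-acetyl-7-[(E)-2-iodoethenyl]-2-methyl-DHI-6-yl]but-2-enoate
Product: 25 (2Z)-4-[3-acetyl-7-[(E)-2-iodoethenyl]-2-methyl-DHI-6-yl]but-2-enoic acid
Conditions: Me3SnOH, 1,2-dichloroethane, 70 °C
Reagents that add atoms: trimethyltin hydroxide, C[Sn](C)(C)O
Why: mild, near-neutral ester hydrolysis gives the acid without epimerising C-3 or isomerising the (Z)-alkene.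

Step 22
Reactants: 25 (2Z)-4-[3-acetyl-7-[(E)-2-iodoethenyl]-2-methyl-DHI-6-yl]but-2-enoic acid; 26 N2-(tert-butoxycarbonyl)-L-ornithine
Product: 28 N2-(tert-butoxycarbonyl)-N5-[(2Z)-4-[3-acetyl-7-[(E)-2-iodoethenyl]-2-methyl-DHI-6-yl]but-2-enoyl]-L-ornithine, via NHS ester 27 (not isolated)
Conditions: N-hydroxysuccinimide, EDC·HCl, CH2Cl2, rt; then 26, iPr2NEt, DMF, rt
Reagents that add atoms: none
Why: active-ester amidation acylates the only free amine of 26 (the δ-NH2), so the ornithine carboxylic acid needs no protection.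

Step 23
Reactants: 28 N2-(tert-butoxycarbonyl)-N5-[(2Z)-4-[3-acetyl-7-[(E)-2-iodoethenyl]-2-methyl-DHI-6-yl]but-2-enoyl]-L-ornithine
Product: 30 tert-butyl (2S)-2-[3-[[(2Z)-4-[3-acetyl-7-[(E)-2-iodoethenyl]-2-methyl-DHI-6-yl]but-2-enoyl]amino]propyl]-3-hydroxy-5-oxo-2,5-dihydro-1H-pyrrole-1-carboxylate, via acyl Meldrum's acid 29 (not isolated)
Conditions: Meldrum's acid, EDC·HCl, DMAP, CH2Cl2, 0 °C to rt; then EtOAc, reflux
Reagents that add atoms: Meldrum's acid, CC1(C)OC(=O)CC(=O)O1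
Why: Jouin tetramic acid synthesis, in which C-acylation of Meldrum's acid is followed by thermal ring closure of the carbamate nitrogen with loss of acetone and CO2; the ornithine α-centre is retained.

Step 24
Reactants: 30 tert-butyl (2S)-2-[3-[[(2Z)-4-[3-acetyl-7-[(E)-2-iodoethenyl]-2-methyl-DHI-6-yl]but-2-enoyl]amino]propyl]-3-hydroxy-5-oxo-2,5-dihydro-1H-pyrrole-1-carboxylate
Product: 31 N-Boc macrocycle (32 carrying Boc on the tetramic acid nitrogen)
Conditions: Pd2(dba)3 (5 mol%), Xantphos (12 mol%), CO (1 atm), MgCl2 (2 equiv), Et3N (4 equiv), MeCN/THF, 60 °C, slow addition of 30 to 1 mM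
Reagents that add atoms: carbon monoxide, [C-]#[O+]
Why: Proposed new method: intramolecular palladium-catalysed carbonylative C-3 acylation of a tetramic acid by an alkenyl iodide – oxidative addition of the (E)-alkenyl iodide to zerovalent palladium and CO insertion give an alkenoyl–palladium iodide (divalent palladium), which is captured at C-3 by the magnesium-chelated tetramate enolate (soft enolisation with MgCl2/Et3N) with retention of alkene geometry, so the enone–C-3 bond and the 16-membered ring form in one operation and the chelated 3-acyl tetramate is the thermodynamic sink; Xantphos favours acyl-palladium formation at 1 atm and high dilution suppresses oligomers; the closest known reaction type is the palladium-catalysed carbonylative C-acylation (α-arylation) of 1,3-dicarbonyl compounds with aryl iodides, together with the 3-acylation of tetramic acids by activated acids.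

Step 25
Reactants: 31 N-Boc macrocycle (32 carrying Boc on the tetramic acid nitrogen)
Product: 32 target CNP0320820.1 (16-membered macrolactam of the 3-acetyl-2-methyl-decahydro-as-indacene core with the L-ornithine-derived 3-acyl tetramic acid)
Conditions: TFA, CH2Cl2, 0 °C
Reagents that add atoms: none
Why: acidolysis removes the Boc group as isobutene and CO2, and the acyl tetramic acid, (Z)-enamide and (E)-enone are stable to acid.

## Compound list

1 | (4R)-4-benzyl-1,3-oxazolidin-2-one | O=C1OC[C@@H](Cc2ccccc2)N1 | starting material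
2 | (2E)-but-2-enoyl chloride | C/C=C/C(Cl)=O | starting material
3 | (4R)-4-benzyl-3-[(2E)-but-2-enoyl]-1,3-oxazolidin-2-one | C/C=C/C(=O)N1C(=O)OC[C@H]1Cc1ccccc1 | intermediate
4 | (4R)-4-benzyl-3-[(3R)-3-methylhex-5-enoyl]-1,3-oxazolidin-2-one | C=CC[C@@H](C)CC(=O)N1C(=O)OC[C@H]1Cc1ccccc1 | intermediate
5 | (4R)-3-[(2S,3R)-2-acetyl-3-methylhex-5-enoyl]-4-benzyl-1,3-oxazolidin-2-one | CC(=O)[C@H]([C@H](C)CC=C)C(=O)N1C(=O)OC[C@H]1Cc1ccccc1 | intermediate
6 | (4R)-4-benzyl-3-[(2S,3R)-2-[(1R)-1-hydroxyethyl]-3-methylhex-5-enoyl]-1,3-oxazolidin-2-one | C[C@@H](O)[C@H]([C@H](C)CC=C)C(=O)N1C(=O)OC[C@H]1Cc1ccccc1 | intermediate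
7 | (4R)-4-benzyl-3-[(2S,3R)-2-[(1R)-1-(TBSO)ethyl]-3-methylhex-5-enoyl]-1,3-oxazolidin-2-one | C[C@@H](O[Si](C)(C)C(C)(C)C)[C@H]([C@H](C)CC=C)C(=O)N1C(=O)OC[C@H]1Cc1ccccc1 | intermediate
8 | (2R,3R)-2-[(1R)-1-(TBSO)ethyl]-3-methylhex-5-en-1-ol | C[C@@H](O[Si](C)(C)C(C)(C)C)[C@H]([C@H](C)CC=C)CO | intermediate
9 | (2R,3R,5E)-2-[(1R)-1-(TBSO)ethyl]-7,7-diethoxy-3-methylhept-5-en-1-ol | C[C@@H](O[Si](C)(C)C(C)(C)C)[C@H]([C@H](C)C/C=C/C(OCC)OCC)CO | intermediate
10 | (2S,3R,5E)-2-[(1R)-1-(TBSO)ethyl]-7,7-diethoxy-3-methylhept-5-enal | C[C@@H](O[Si](C)(C)C(C)(C)C)[C@H]([C@H](C)C/C=C/C(OCC)OCC)C=O | intermediate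
11 | penta-1,4-dien-3-ol | C=CC(O)C=C | starting material
12 | (3E)-5-bromopenta-1,3-diene | C=C/C=C/CBr | intermediate
13 | diethyl [(2E)-penta-2,4-dien-1-yl]phosphonate | C=C/C=C/CP(=O)(OCC)OCC | intermediate
14 | (3E,5E,7R,8R,10E)-7-[(1R)-1-(TBSO)ethyl]-12,12-diethoxy-8-methyldodeca-1,3,5,10-tetraene | C[C@@H](O[Si](C)(C)C(C)(C)C)[C@H]([C@H](C)C/C=C/C(OCC)OCC)/C=C/C=C/C=C | intermediate
15 | (2E,5R,6R,7E,9E)-6-[(1R)-1-(TBSO)ethyl]-5-methyldodeca-2,7,9,11-tetraenal | C[C@@H](O[Si](C)(C)C(C)(C)C)[C@H]([C@H](C)C/C=C/C=O)/C=C/C=C/C=C | intermediate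
16 | 1-[(1R)-1-(TBSO)ethyl]-5-ethenyl-2-methyl-2,3,3a,4,5,7a-hexahydro-1H-indene-4-carbaldehyde (tc; trans ring fusion) | C[C@@H](O[Si](C)(C)C(C)(C)C)[C@H]1[C@@H]2C=C[C@H](C=C)[C@H](C=O)[C@H]2C[C@H]1C | intermediate
17 | methyl (2E)-3-[1-[(1R)-1-(TBSO)ethyl]-4-formyl-2-methyl-2,3,3a,4,5,7a-hexahydro-1H-inden-5-yl]prop-2-enoate (tc) | C[C@@H](O[Si](C)(C)C(C)(C)C)[C@H]1[C@@H]2C=C[C@H](/C=C/C(=O)OC)[C@H](C=O)[C@H]2C[C@H]1C | intermediate
18 | methyl (2E)-3-[1-[(1R)-1-(TBSO)ethyl]-2-methyl-4-[(1E)-3-oxoprop-1-en-1-yl]-2,3,3a,4,5,7a-hexahydro-1H-inden-5-yl]prop-2-enoate (tc) | C[C@@H](O[Si](C)(C)C(C)(C)C)[C@H]1[C@@H]2C=C[C@H](/C=C/C(=O)OC)[C@H](/C=C/C=O)[C@H]2C[C@H]1C | intermediate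
19 | methyl 2-[3-[(1R)-1-(TBSO)ethyl]-7-formyl-2-methyl-DHI-6-yl]acetate | C[C@@H](O[Si](C)(C)C(C)(C)C)[C@H]1[C@@H]2C=C[C@@H]3[C@@H](CC(=O)OC)[C@H](C=O)C[C@@H]3[C@H]2C[C@H]1C | intermediate
20 | methyl 2-[3-[(1R)-1-(TBSO)ethyl]-7-[(E)-2-iodoethenyl]-2-methyl-DHI-6-yl]acetate | C[C@@H](O[Si](C)(C)C(C)(C)C)[C@H]1[C@@H]2C=C[C@@H]3[C@@H](CC(=O)OC)[C@H](/C=C/I)C[C@@H]3[C@H]2C[C@H]1C | intermediate
21 | 2-[3-[(1R)-1-(TBSO)ethyl]-7-[(E)-2-iodoethenyl]-2-methyl-DHI-6-yl]acetaldehyde | C[C@@H](O[Si](C)(C)C(C)(C)C)[C@H]1[C@@H]2C=C[C@@H]3[C@@H](CC=O)[C@H](/C=C/I)C[C@@H]3[C@H]2C[C@H]1C | intermediate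
22 | methyl (2Z)-4-[3-[(1R)-1-(TBSO)ethyl]-7-[(E)-2-iodoethenyl]-2-methyl-DHI-6-yl]but-2-enoate | C[C@@H](O[Si](C)(C)C(C)(C)C)[C@H]1[C@@H]2C=C[C@@H]3[C@@H](C/C=C\C(=O)OC)[C@H](/C=C/I)C[C@@H]3[C@H]2C[C@H]1C | intermediate
23 | methyl (2Z)-4-[3-[(1R)-1-hydroxyethyl]-7-[(E)-2-iodoethenyl]-2-methyl-DHI-6-yl]but-2-enoate | C[C@@H](O)[C@H]1[C@@H]2C=C[C@@H]3[C@@H](C/C=C\C(=O)OC)[C@H](/C=C/I)C[C@@H]3[C@H]2C[C@H]1C | intermediate
24 | methyl (2Z)-4-[3-acetyl-7-[(E)-2-iodoethenyl]-2-methyl-DHI-6-yl]but-2-enoate | CC(=O)[C@H]1[C@@H]2C=C[C@@H]3[C@@H](C/C=C\C(=O)OC)[C@H](/C=C/I)C[C@@H]3[C@H]2C[C@H]1C | intermediate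
25 | (2Z)-4-[3-acetyl-7-[(E)-2-iodoethenyl]-2-methyl-DHI-6-yl]but-2-enoic acid | CC(=O)[C@H]1[C@@H]2C=C[C@@H]3[C@@H](C/C=C\C(=O)O)[C@H](/C=C/I)C[C@@H]3[C@H]2C[C@H]1C | intermediate
26 | N2-(tert-butoxycarbonyl)-L-ornithine (Boc-Orn-OH) | CC(C)(C)OC(=O)N[C@@H](CCCN)C(=O)O | starting material
27 | 2,5-dioxopyrrolidin-1-yl (2Z)-4-[3-acetyl-7-[(E)-2-iodoethenyl]-2-methyl-DHI-6-yl]but-2-enoate | CC(=O)[C@H]1[C@@H]2C=C[C@@H]3[C@@H](C/C=C\C(=O)ON4C(=O)CCC4=O)[C@H](/C=C/I)C[C@@H]3[C@H]2C[C@H]1C | intermediate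
28 | N2-(tert-butoxycarbonyl)-N5-[(2Z)-4-[3-acetyl-7-[(E)-2-iodoethenyl]-2-methyl-DHI-6-yl]but-2-enoyl]-L-ornithine | CC(=O)[C@H]1[C@@H]2C=C[C@@H]3[C@@H](C/C=C\C(=O)NCCC[C@H](NC(=O)OC(C)(C)C)C(=O)O)[C@H](/C=C/I)C[C@@H]3[C@H]2C[C@H]1C | intermediate
29 | acyl Meldrum's acid of 28: 5-[(2S)-2-(Boc-amino)-1-hydroxy-5-[[(2Z)-4-[3-acetyl-7-[(E)-2-iodoethenyl]-2-methyl-DHI-6-yl]but-2-enoyl]amino]pentylidene]-2,2-dimethyl-1,3-dioxane-4,6-dione | CC(=O)[C@H]1[C@@H]2C=C[C@@H]3[C@@H](C/C=C\C(=O)NCCC[C@H](NC(=O)OC(C)(C)C)C(O)=C4C(=O)OC(C)(C)OC4=O)[C@H](/C=C/I)C[C@@H]3[C@H]2C[C@H]1C | intermediate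
30 | tert-butyl (2S)-2-[3-[[(2Z)-4-[3-acetyl-7-[(E)-2-iodoethenyl]-2-methyl-DHI-6-yl]but-2-enoyl]amino]propyl]-3-hydroxy-5-oxo-2,5-dihydro-1H-pyrrole-1-carboxylate | CC(=O)[C@H]1[C@@H]2C=C[C@@H]3[C@@H](C/C=C\C(=O)NCCC[C@@H]4N(C(=O)OC(C)(C)C)C(=O)C=C4O)[C@H](/C=C/I)C[C@@H]3[C@H]2C[C@H]1C | intermediate
31 | N-Boc macrocycle (32 carrying Boc on the tetramic acid nitrogen) | CC(=O)[C@H]1[C@@H]2C=C[C@@H]3[C@H]4C/C=C\C(=O)NCCC[C@@H]5N(C(=O)OC(C)(C)C)C(=O)C(=C5O)C(=O)/C=C/[C@@H]4C[C@@H]3[C@H]2C[C@H]1C | intermediate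
32 | target CNP0320820.1 (16-membered macrolactam of the 3-acetyl-2-methyl-decahydro-as-indacene core with the L-ornithine-derived 3-acyl tetramic acid; tc) | CC(=O)[C@H]1[C@@H]2C=C[C@@H]3[C@H]4C/C=C\C(=O)NCCC[C@@H]5NC(=O)C(=C5O)C(=O)/C=C/[C@@H]4C[C@@H]3[C@H]2C[C@H]1C | target

## Step count and risk

Total step count: 25 (23 on the main line plus 2 for phosphonate 13). Longest linear sequence: 23 steps (steps 1–8 and 11–25, from 1 and 2 to 32).

The three steps most likely to fail: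

Step 24 (the proposed new carbonylative macrocyclisation). The risks are O- versus C-acylation of the tetramate, oligomerisation, and catalyst inhibition by the chelating product. The fallback uses known chemistry only; it sets out from 25 and comes back at 32. EDC/HOBt coupling of 25 with methyl N2-Boc-L-ornithinate gives the amide ester F6. Pd(OAc)2/PPh3-catalysed hydroxycarbonylation of the alkenyl iodide (CO, H2O, Et3N, DMF) gives the (E)-propenoic acid F7. Meldrum's acid, EDC and DMAP give the acyl Meldrum's acid F8. TFA removes the Boc group to give the amine F9, handled as its salt. Slow addition of F9 to refluxing toluene containing Et3N generates the acylketene, which the amine traps to give the macrocyclic β-keto amide F10 (acylketene macrolactamisation). KOtBu in tBuOH then effects Lacey–Dieckmann cyclisation to 32; base contact is kept short to protect C-3.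

Step 15 (reductive Michael cyclisation). The enamine may add slowly to an enoate, which is a weaker acceptor than the enones normally used, and the C-6 selectivity rests on A(1,3) strain. The fallback sets out from 18 and comes back at 19. A PMe3-catalysed intramolecular Rauhut–Currier reaction (tert-amyl alcohol, rt), in which the phosphine adds to the more electrophilic enal and the resulting enolate closes onto the enoate, gives the cyclopentene carbaldehyde F5. Conjugate reduction with [(Ph3P)CuH]6, followed by brief DBU equilibration of the C-7 aldehyde to the trans isomer, gives 19.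

Step 12 (acetal hydrolysis and organocatalytic intramolecular Diels–Alder reaction). The risks are polymerisation of the terminal triene, slow iminium formation, and incomplete endo or facial control. The fallback replaces catalyst control by auxiliary control; it sets out from 14 and comes back at 16. Compound 14 is hydrolysed (aqueous oxalic acid, THF) to the tetraenal 15, which is isolated. NaClO2/NaH2PO4/2-methylbut-2-ene oxidation gives the tetraenoic acid F1. tBuCOCl/Et3N and then the lithium salt of (4S)-4-benzyl-1,3-oxazolidin-2-one give the trienimide F2. Me2AlCl (CH2Cl2, −30 °C) promotes the auxiliary-controlled Evans intramolecular Diels–Alder reaction to the cycloadduct imide F3. LiBH4 releases the primary alcohol F4, and Dess–Martin oxidation gives 16.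

Further compounds

F1 | step 12 | (2E,5R,6R,7E,9E)-6-[(1R)-1-(TBSO)ethyl]-5-methyldodeca-2,7,9,11-tetraenoic acid | C[C@@H](O[Si](C)(C)C(C)(C)C)[C@H]([C@H](C)C/C=C/C(=O)O)/C=C/C=C/C=C
F2 | step 12 | (4S)-4-benzyl-3-[(2E,5R,6R,7E,9E)-6-[(1R)-1-(TBSO)ethyl]-5-methyldodeca-2,7,9,11-tetraenoyl]-1,3-oxazolidin-2-one | C[C@@H](O[Si](C)(C)C(C)(C)C)[C@H]([C@H](C)C/C=C/C(=O)N1C(=O)OC[C@@H]1Cc1ccccc1)/C=C/C=C/C=C
F3 | step 12 | (4S)-4-benzyl-3-[[1-[(1R)-1-(TBSO)ethyl]-5-ethenyl-2-methyl-2,3,3a,4,5,7a-hexahydro-1H-inden-4-yl]carbonyl]-1,3-oxazolidin-2-one (tc) | C[C@@H](O[Si](C)(C)C(C)(C)C)[C@H]1[C@@H]2C=C[C@H](C=C)[C@H](C(=O)N3C(=O)OC[C@@H]3Cc3ccccc3)[C@H]2C[C@H]1C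
F4 | step 12 | [1-[(1R)-1-(TBSO)ethyl]-5-ethenyl-2-methyl-2,3,3a,4,5,7a-hexahydro-1H-inden-4-yl]methanol (tc) | C[C@@H](O[Si](C)(C)C(C)(C)C)[C@H]1[C@@H]2C=C[C@H](C=C)[C@H](CO)[C@H]2C[C@H]1C
F5 | step 15 | methyl 2-[3-[(1R)-1-(TBSO)ethyl]-7-formyl-2-methyl-1,2,3,3a,5a,6,8a,8b-octahydro-as-indacen-6-yl]acetate (tc) | C[C@@H](O[Si](C)(C)C(C)(C)C)[C@H]1[C@@H]2C=C[C@@H]3[C@@H](CC(=O)OC)C(C=O)=C[C@@H]3[C@H]2C[C@H]1C
F6 | step 24 | methyl N2-(tert-butoxycarbonyl)-N5-[(2Z)-4-[3-acetyl-7-[(E)-2-iodoethenyl]-2-methyl-DHI-6-yl]but-2-enoyl]-L-ornithinate | CC(=O)[C@H]1[C@@H]2C=C[C@@H]3[C@@H](C/C=C\C(=O)NCCC[C@H](NC(=O)OC(C)(C)C)C(=O)OC)[C@H](/C=C/I)C[C@@H]3[C@H]2C[C@H]1C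
F7 | step 24 | (2E)-3-[3-acetyl-6-[(2Z)-4-[[(4S)-4-(Boc-amino)-5-methoxy-5-oxopentyl]amino]-4-oxobut-2-en-1-yl]-2-methyl-decahydro-as-indacen-7-yl]prop-2-enoic acid (tc) | CC(=O)[C@H]1[C@@H]2C=C[C@@H]3[C@@H](C/C=C\C(=O)NCCC[C@H](NC(=O)OC(C)(C)C)C(=O)OC)[C@H](/C=C/C(=O)O)C[C@@H]3[C@H]2C[C@H]1C
F8 | step 24 | acyl Meldrum's acid of F7 (5-(1-hydroxyprop-2-enylidene)-2,2-dimethyl-1,3-dioxane-4,6-dione unit on C-7) | CC(=O)[C@H]1[C@@H]2C=C[C@@H]3[C@@H](C/C=C\C(=O)NCCC[C@H](NC(=O)OC(C)(C)C)C(=O)OC)[C@H](/C=C/C(O)=C4C(=O)OC(C)(C)OC4=O)C[C@@H]3[C@H]2C[C@H]1C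
F9 | step 24 | free α-amine of F8 (Boc removed; written in neutral form) | CC(=O)[C@H]1[C@@H]2C=C[C@@H]3[C@@H](C/C=C\C(=O)NCCC[C@H](N)C(=O)OC)[C@H](/C=C/C(O)=C4C(=O)OC(C)(C)OC4=O)C[C@@H]3[C@H]2C[C@H]1C
F10 | step 24 | macrocyclic β-keto amide methyl ester (seco-Dieckmann precursor of 32; enone C(=O)CH2C(=O)NH joined to the ornithine α-nitrogen) | CC(=O)[C@H]1[C@@H]2C=C[C@@H]3[C@H]4C/C=C\C(=O)NCCC[C@@H](C(=O)OC)NC(=O)CC(=O)/C=C/[C@@H]4C[C@@H]3[C@H]2C[C@H]1C
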